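The earlier runs and the new flask are calculated for an exercise; noise was put on by code.

Slowness struck me first: the eta flask took 10.0 h to reach 40.2 % of target, while the beta flask, at 17.1 times its loading, stood at 44.7 % after 1.50 h.

| flask | substrate | enzyme | remark | time |
|---|---|---|---|---|
| eta | 13 mM | 1.7 × 10⁻⁴ mol% (in portions, 3) | run made earlier; portions every 1.0 h |  |
| beta | 13 mM | 0.0029 mol% (in portions, 3) | run made earlier; portions every 1.0 h |  |
| north-west | 13 mM | 1.5 × 10⁻⁴ mol% (in portions, 3) | the portions of enzyme follow each other after 1.0 h, the first at the start | 10 h |
| north | 13 mM | 3.0 × 10⁻⁴ mol% (in portions, 3) | the portions of enzyme follow each other after 1.0 h, the first at the start | 10 h |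
| east | 13 mM | 6.0 × 10⁻⁴ mol% (in portions, 3) | the portions of enzyme follow each other after 1.0 h, the first at the start | 10 h |
| south | 13 mM | 0.0012 mol% (in portions, 3) | the portions of enzyme follow each other after 1.0 h, the first at the start | 10 h |
| south-east | 13 mM | 0.0025 mol% (in portions, 3) | the portions of enzyme follow each other after 1.0 h, the first at the start | 10 h |

- eta (time / h: target / %): 1.33: 3.3; 3.00: 12.7; 4.00: 17.8; 6.00: 27.2; 8.00: 34.1; 10.0: 40.2
- beta (time / h: target / %): 0.500: 16.9; 1.50: 44.7; 3.00: 46.4; 4.00: 44.9; 6.00: 42.8; 8.00: 43.4; 10.0: 43.0

(scatter of a reading: 0.5 percentage points)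

- the analysis behind the earlier runs scatters by 0.5 percentage points, standard deviation
- steps thought possible: substrate + enzyme -> target + enzyme; target + enzyme <-> isomer of the product + enzyme
- "hardly changes" means that all values lie within two and a half points (for a concentration: within two and a half percent of the largest)

1. amount of target at the end, in percent of the substrate charged for north-west, north, east, south, south-east, in this order
2. how that number moves from the first to the last of them (rises, then falls / rises all the way / hardly changes / falls, then rises / falls all the way)

The bench rule says that enzyme trades against time, and target was still climbing in the eta flask at 10.0 h, so I tried it. For north-west at the end, 1.35 × 10⁻⁵ h is the enzyme-time, Θ: each portion's loading, taken as a fraction, multiplied by the hours it has been in the flask, summed over the portions. The eta flask at 4.00 h has Θ = 5.10 × 10⁻⁶ h, and the beta flask at 0.500 h, with one portion in, has 4.83 × 10⁻⁶ h. Their readings, 17.8 % and 16.9 %, nearly meet, so I read both runs as one curve in Θ.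

The simpler rule, more enzyme-time for more target, has a border. The beta flask read 44.7 % at Θ = 1.93 × 10⁻⁵ h and 46.4 % at 5.80 × 10⁻⁵ h, then sank to 43.0 %. That highest reading stands at 3.79 times the Θ of the eta flask's end. I call the rising part of the curve kinetic control and the flat tail of the beta flask thermodynamic control.

My own reckoning took one multiplication per flask. North-west has less enzyme-time than the eta flask's end, and scaling gave me about 35.5 %. North, at 2.70 × 10⁻⁵ h, falls in the gap between the beta flask's readings at 1.50 h and 3.00 h, so I gave it no figure. East, at 5.40 × 10⁻⁵ h, sits beside the reading the beta flask gave at 3.00 h, and south and south-east lie on the tail, so I expected the row to rise and then fall.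

The forecast gave 37 %, 50 %, 47 %, 44 % and 43 %, and called the shape "rises, then falls". It differs from mine at north-west and puts a number on north, which it marks “near the peak (interpolated, least certain)”.

The flasks gave 36.8 %, 50.3 %, 48.3 %, 43.5 % and 43.3 %, so the row rises, then falls.

    substrate + enzyme → target + enzyme, rate k1*[substrate]*[enzyme]/(1 + ([substrate]/Km1)) (9.36 mM, k = 7.30 × 10⁶ L mol⁻¹ h⁻¹)
    target + enzyme ⇌ isomer of the product + enzyme, rate k2*[enzyme]*[target] forward; the back reaction follows from the equilibrium constant (K = 1.31, k = 3.16 × 10⁶ L mol⁻¹ h⁻¹)

The row turned at a loading of 3.9 × 10⁻⁴ mol%, which is Θ = 3.49 × 10⁻⁵ h, inside that gap. North-west at 5.00 h and east at 2.00 h share Θ = 6.00 × 10⁻⁶ h, and they held 20.1 % and 20.1 % of target. In north-west at 10.0 h, each step taken net, target was being made faster than it was used up, by a factor of 2.43.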